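**Assumption (chemistry):** the SMILES string is read as the all-E (6S,3′S,6′S) isomer with the C3′ hydroxyl trans to the chain at C6′ (ring A = unsubstituted ring C1–C6, ring B = hydroxylated ring C1′–C6′, chain C7–C7′), and crocetindial 12 is taken as a purchasable C20 building block.

## Structural features

The target is an all-E C40 carotenoid in which a nonaene chain C7–C7′ with methyl branches at C9, C13, C13′ and C9′ is bonded through the sp3 carbons C6 and C6′ to two 2,6,6-trimethylcyclohex-2-enyl rings, ring A (no oxygen) and ring B (hydroxyl at C3′). There are three stereocentres, C6 (S), C6′ (S) and C3′ (S); C6 and C6′ are separated by the whole chain, and C3′ and C6′ stand 1,4 across the ring B double bond C4′=C5′ with the hydroxyl trans to the chain. C6 and C6′ are tertiary, allylic to both the ring alkene and the polyene, and each stands next to a quaternary carbon (C1, C1′), so they are hard to make by intermolecular C–C bond formation and can lose their configuration when the ring double bond moves into conjugation. Fragile groups are the polyene (light, oxygen, acid) and the allylic C3′ alcohol, which ionises easily in acid. The chain itself is routine; the real difficulty is the absolute control of two remote but identical ring stereocentres and the relative control of C3′. The key step exploits the array C4, C5(CH3), C6(H), C1(CH3)2 present in each ring: an oxygen on C4 of the C5=C6 double-bond isomer is in a 1,3-allylic relation to C6, so a [2,3]-sigmatropic shift from that oxygen forms C6–C7, places the double bond at C4=C5 and sets C6 in one operation. Because C6 and C6′ have the same configuration, one rearrangement product can supply both rings. In one sentence, the route is the Wittig–Still rearrangement of the stannylmethyl ether 4 of an enantioenriched 2,4,4-trimethylcyclohex-2-enol, which moves the carbinol stereocentre to C6 next to the quaternary carbon.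

## Logic of the disconnections

19 ⇒ 18. Only the O–Si bond at C3′ is cut. The allylic C3′ hydroxyl is masked to the end because it would be deprotonated in the last coupling and is labile to acid. The skeleton is not simplified, but the last C–C bond can then be made under strong base. The forward step must remove silicon without acid.

18 ⇒ 15 + 11 (through 17 and 16). The C7′=C8′ double bond is cut. Cutting at the ring–chain junction puts both stereocentres of ring B into a C10 piece and makes C7′, not C8′, the nucleophilic carbon, so that C6′ is never α to a carbonyl group. C40 falls to C30 + C10. The forward step has to give the E alkene and must not touch the O–Si bond or the chain.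

15 ⇒ 8 + 12 (through 14 and 13). The C7=C8 double bond is cut in the same way. The whole chain C8–C8′ becomes the symmetric, purchasable 12, and ring A becomes the C10 piece 8. The forward step has to stop after one of the two equivalent aldehyde carbons has reacted.

11 ⇒ 10 ⇒ 9 ⇒ 8. The O–Si bond and then the C3′–O bond are removed. Without the oxygen the ring B piece is identical with the ring A piece, so one compound serves both halves and C6 and C6′ are set only once. Three steps are spent, a second enantioselective sequence is saved. The forward steps need an allylic oxidation that picks C3′ and a reduction whose face is chosen by C6′.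

8 ⇒ 7 ⇒ 6. The S–O bonds and then the C7–S bond are cut. The C10 piece is returned to a primary alcohol. The forward steps are a substitution at a β-branched primary carbon and an S-oxidation that must leave the ring alkene.

6 ⇒ 4 (through 5), the key disconnection. The C6–C7 bond is cut, the double bond is moved from C4=C5 to C5=C6, and C7 is reattached through oxygen to C4. The tertiary stereocentre C6, allylic and next to the quaternary C1, is traded for a secondary carbinol centre that is far easier to set, and the position of the ring double bond becomes a consequence of the mechanism. The forward step must be suprafacial and must win over the [1,2] shift.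

4 ⇒ 2 ⇒ 1 (through 3). The O–CH2 bond and then the C4–H bond are cut. This leads to 1, achiral and purchasable, with all nine ring carbons in place. The forward steps need an O-alkylation that does not touch C4 and a catalyst-controlled 1,2-reduction.

## Other disconnections considered

Alternative 1: C11=C12 and C11′=C12′ are cut (C15 + C10 + C15), the plan that comes to mind first. Forward, (S)-α-ionone A1 would be homologated to the ring A phosphonium salt A2 and, after oxidation at C3′ and reduction, to the hydroxylated ring B salt A3, and both would be joined by two Wittig reactions to the C10 dialdehyde A4. This cut does nothing for C6 and C6′, since A1 would have to come from resolution of the racemate. A3 forces the acid-labile allylic C3′ alcohol through the acidic conditions of phosphonium salt formation, or needs protection. Each half needs its own homologation, and the two carbonyl groups of an oxidised ionone must be told apart, so the step count is higher than in the chosen plan.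

Alternative 2: the ring bond C1–C6 is cut (cationic cyclisation of an acyclic precursor). Forward, the geranyl sulfone A5 would be cyclised by a chiral proton source to 8 directly. The cation at C5 can lose a proton from C4, from C6 or from the methyl group, and the same acid can move the double bond into the tetrasubstituted position, which erases C6. The enantiofacial choice would rest on protonation of a remote alkene in a flexible chain that offers the catalyst no anchoring group. In the chosen plan the position of the double bond and the configuration of C6 both follow from a concerted mechanism.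

Alternative 3: the C6–C7 bond is cut by a [3,3] instead of a [2,3] shift. Forward, Johnson–Claisen rearrangement of 2 under orthoester conditions would give ester A6 with the same transfer of chirality. It delivers two carbons with C8 as a carboxyl carbon, so C7 cannot serve as the sulfonyl nucleophile. C7=C8 would then have to be made by addition to C8 and dehydration, without control over where the new double bond forms relative to C6, and with several extra redox steps per ring. The weak acid at high temperature is a further risk for the ring double bond. The [2,3] shift delivers exactly one carbon, at the alcohol level, at low temperature.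

Key step: step 3

## Route

Step 1
Reactants: 1 2,4,4-trimethylcyclohex-2-en-1-one
Product: 2 (1R)-2,4,4-trimethylcyclohex-2-en-1-ol
Conditions: (S)-1-methyl-3,3-diphenyltetrahydro-1H,3H-pyrrolo[1,2-c][1,3,2]oxazaborole (10 mol%), BH3·SMe2, THF, −20 °C; MeOH, then aqueous work-up
Reagents that add atoms: none
Why: Corey–Bakshi–Shibata reduction; the ketone binds to the catalyst boron with its alkenyl arm (C2 with its methyl group) as the large group, and the (S)-catalyst then delivers hydride to the face that gives the (R)-carbinol. 2-Substituted cyclohexenones are among the best substrates, and activation at oxygen ensures 1,2-reduction.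

Step 2
Reactants: 2 (1R)-2,4,4-trimethylcyclohex-2-en-1-ol
Product: 4 tributyl({[(1R)-2,4,4-trimethylcyclohex-2-en-1-yl]oxy}methyl)stannane, via potassium alkoxide 3 (not isolated)
Conditions: KH, THF, 0 °C; then Bu3SnCH2I, 18-crown-6 (cat.), 0 °C → rt
Reagents that add atoms: tributyl(iodomethyl)stannane, CCCC[Sn](CCCC)(CCCC)CI
Why: Williamson ether synthesis on the potassium alkoxide with a reactive primary iodide; the C–O bond of the stereocentre is not touched, so the (R) configuration is kept.

Step 3
Reactants: 4 tributyl({[(1R)-2,4,4-trimethylcyclohex-2-en-1-yl]oxy}methyl)stannane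
Product: 6 [(1S)-2,6,6-trimethylcyclohex-2-en-1-yl]methanol, via lithiomethyl ether 5 (not isolated)
Conditions: n-BuLi, THF, −78 → −40 °C; then H2O
Reagents that add atoms: none
Why: Tin–lithium exchange gives the α-alkoxymethyllithium 5, which rearranges by a concerted [2,3]-sigmatropic shift through a five-membered envelope transition state: the O–C4 bond breaks while C7–C6 forms and the double bond moves from C5=C6 to C4=C5. The closest known reaction type is the Wittig–Still rearrangement of stannylmethyl ethers of cyclic secondary allylic alcohols. No ring is closed; the six-membered ring is kept and only its double bond is transposed. The new stereocentre C6 is controlled by the carbinol centre C4, because within the ring the shift can only be suprafacial: the CH2 group is delivered to the face of C6 that carried the oxygen, so (R) at C4 becomes (S) at C6. The selectivity needed is [2,3] over the radical-pair [1,2] shift and over protonation of 5. It is secured by the low temperature and by the half-chair with the C4–O bond pseudoaxial, which is favoured because it relieves strain with the C5 methyl group and which aligns the C–O bond with the π system. In that half-chair the pseudoaxial methyl group of C1 lies on the face opposite to the migrating group, so the bond next to the quaternary carbon forms against a pseudoequatorial methyl group only. The driving force is the change of an unstabilised carbanion into a lithium alkoxide. The same product later supplies ring B, so this one operation sets C6 and C6′.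

Step 4
Reactants: 6 [(1S)-2,6,6-trimethylcyclohex-2-en-1-yl]methanol
Product: 7 1-phenyl-5-({[(1S)-2,6,6-trimethylcyclohex-2-en-1-yl]methyl}sulfanyl)-1H-tetrazole
Conditions: 1-phenyl-1H-tetrazole-5-thiol, PPh3, DIAD, THF, 0 °C → rt
Reagents that add atoms: 1-phenyl-1H-tetrazole-5-thiol, Sc1nnnn1-c1ccccc1
Why: Mitsunobu reaction; the primary alcohol is activated as its oxyphosphonium ion and displaced by the acidic thiol at C7. C6 is not involved, so its configuration is retained.

Step 5
Reactants: 7 1-phenyl-5-({[(1S)-2,6,6-trimethylcyclohex-2-en-1-yl]methyl}sulfanyl)-1H-tetrazole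
Product: 8 1-phenyl-5-({[(1S)-2,6,6-trimethylcyclohex-2-en-1-yl]methyl}sulfonyl)-1H-tetrazole
Conditions: (NH4)6Mo7O24·4H2O (10 mol%), 30% aq. H2O2, EtOH, 0 °C → rt
Reagents that add atoms: hydrogen peroxide, OO
Why: Molybdate-catalysed oxidation of sulfide to sulfone; the peroxomolybdate oxidises sulfur much faster than a hindered trisubstituted alkene that has no directing hydroxyl group.

Step 6 (run on the part of 8 meant for ring B)
Reactants: 8 1-phenyl-5-({[(1S)-2,6,6-trimethylcyclohex-2-en-1-yl]methyl}sulfonyl)-1H-tetrazole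
Product: 9 (4S)-3,5,5-trimethyl-4-{[(1-phenyl-1H-tetrazol-5-yl)sulfonyl]methyl}cyclohex-2-en-1-one
Conditions: Mn(OAc)3·2H2O (10 mol%), t-BuOOH (5 equiv, in decane), 3 Å molecular sieves, EtOAc, rt
Reagents that add atoms: tert-butyl hydroperoxide, CC(C)(C)OO
Why: Radical allylic C–H oxidation with tert-butyl hydroperoxide; C3′ is the only allylic methylene, while the tertiary C6′–H is shielded by C1′ and deactivated towards the electrophilic peroxyl radical by the neighbouring sulfonyl group, so oxygen should enter at C3′ and the peroxide collapse to the enone. The neutral medium avoids deprotonation at C6′ and loss of sulfinate from the product.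

Step 7
Reactants: 9 (4S)-3,5,5-trimethyl-4-{[(1-phenyl-1H-tetrazol-5-yl)sulfonyl]methyl}cyclohex-2-en-1-one
Product: 10 (1S,4S)-3,5,5-trimethyl-4-{[(1-phenyl-1H-tetrazol-5-yl)sulfonyl]methyl}cyclohex-2-en-1-ol
Conditions: LiBH(s-Bu)3, THF, −78 °C; then H2O
Reagents that add atoms: none
Why: Substrate-controlled 1,2-reduction of a β,β-disubstituted enone; in the favoured sofa conformer the C6′ substituent is pseudoaxial (away from the C5′ methyl group) and the axial methyl group of C1′ lies on the other face, where it blocks the axial path to C3′. The bulky hydride should therefore enter from the face that carries the C6′ substituent and place the hydroxyl trans to it, which is (S) at C3′.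

Step 8
Reactants: 10 (1S,4S)-3,5,5-trimethyl-4-{[(1-phenyl-1H-tetrazol-5-yl)sulfonyl]methyl}cyclohex-2-en-1-ol
Product: 11 5-({[(1S,4S)-4-{[tert-butyl(dimethyl)silyl]oxy}-2,6,6-trimethylcyclohex-2-en-1-yl]methyl}sulfonyl)-1-phenyl-1H-tetrazole
Conditions: TBSCl, imidazole, DMF, rt
Reagents that add atoms: tert-butyldimethylsilyl chloride, CC(C)(C)[Si](C)(C)Cl
Why: Standard silylation of a secondary allylic alcohol; the ether keeps an alkoxide from attacking the tetrazolyl sulfone in step 10 and carries the acid-sensitive allylic oxygen through the coupling.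

Step 9 (run on the remaining part of 8)
Reactants: 8 1-phenyl-5-({[(1S)-2,6,6-trimethylcyclohex-2-en-1-yl]methyl}sulfonyl)-1H-tetrazole; 12 (2E,4E,6E,8E,10E,12E,14E)-2,6,11,15-tetramethylhexadeca-2,4,6,8,10,12,14-heptaenedial (crocetindial)
Product: 15 (2E,4E,6E,8E,10E,12E,14E,16E)-2,6,11,15-tetramethyl-17-[(1S)-2,6,6-trimethylcyclohex-2-en-1-yl]heptadeca-2,4,6,8,10,12,14,16-octaenal, via potassium sulfonyl carbanion 13 (not isolated), via potassium β-alkoxy sulfone 14 (not isolated)
Conditions: 8, KN(SiMe3)2, DME/THF, −78 °C; added slowly to 12 (3 equiv), THF, −78 °C → rt; argon, dark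
Reagents that add atoms: none
Why: Julia–Kocienski olefination; 13 adds to one aldehyde carbon of 12 to give 14, the tetrazolyl group moves from sulfur to oxygen (Smiles rearrangement), and loss of sulfur dioxide and the tetrazololate forms C7=C8, a sequence that favours the E alkene with conjugated aldehydes. Slow addition of 13 to an excess of 12 limits the second olefination, and C6 cannot epimerise because it is β, not α, to the carbanion.

Step 10
Reactants: 11 5-({[(1S,4S)-4-{[tert-butyl(dimethyl)silyl]oxy}-2,6,6-trimethylcyclohex-2-en-1-yl]methyl}sulfonyl)-1-phenyl-1H-tetrazole; 15 (2E,4E,6E,8E,10E,12E,14E,16E)-2,6,11,15-tetramethyl-17-[(1S)-2,6,6-trimethylcyclohex-2-en-1-yl]heptadeca-2,4,6,8,10,12,14,16-octaenal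
Product: 18 tert-butyl(dimethyl)silyl ether of (6S,3′S,6′S)-ε,ε-caroten-3′-ol, via potassium sulfonyl carbanion 16 (not isolated), via potassium β-alkoxy sulfone 17 (not isolated)
Conditions: 11 (1.3 equiv), KN(SiMe3)2, DME/THF, −78 °C; then 15, −78 °C → rt; argon, dark
Reagents that add atoms: none
Why: Second Julia–Kocienski olefination by the same mechanism closes the chain at C7′=C8′, again with the E geometry expected for a conjugated aldehyde. The O–Si bond is inert to the amide base, and neither C3′ nor C6′ is α to the carbanion.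

Step 11
Reactants: 18 tert-butyl(dimethyl)silyl ether of (6S,3′S,6′S)-ε,ε-caroten-3′-ol
Product: 19 (6S,3′S,6′S)-ε,ε-caroten-3′-ol (target)
Conditions: Bu4NF, THF, 0 °C → rt; argon, dark; crystallisation
Reagents that add atoms: none
Why: Fluoride cleavage of the silyl ether under non-acidic conditions, which avoids ionisation of the allylic C3′–O bond and migration of the ring double bonds; the all-E product should be purified by crystallisation.

## Compound list

1 | 2,4,4-trimethylcyclohex-2-en-1-one | CC1=CC(C)(C)CCC1=O | starting material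
2 | (1R)-2,4,4-trimethylcyclohex-2-en-1-ol | O[C@@H]1CCC(C)(C)C=C1C | intermediate
3 | potassium (1R)-2,4,4-trimethylcyclohex-2-en-1-olate | [K+].[O-][C@@H]1CCC(C)(C)C=C1C | intermediate (not isolated)
4 | tributyl({[(1R)-2,4,4-trimethylcyclohex-2-en-1-yl]oxy}methyl)stannane | CCCC[Sn](CCCC)(CCCC)CO[C@@H]1CCC(C)(C)C=C1C | intermediate
5 | ({[(1R)-2,4,4-trimethylcyclohex-2-en-1-yl]oxy}methyl)lithium | [Li]CO[C@@H]1CCC(C)(C)C=C1C | intermediate (not isolated)
6 | [(1S)-2,6,6-trimethylcyclohex-2-en-1-yl]methanol | CC1=CCCC(C)(C)[C@@H]1CO | intermediate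
7 | 1-phenyl-5-({[(1S)-2,6,6-trimethylcyclohex-2-en-1-yl]methyl}sulfanyl)-1H-tetrazole | CC1=CCCC(C)(C)[C@@H]1CSc1nnnn1-c1ccccc1 | intermediate
8 | 1-phenyl-5-({[(1S)-2,6,6-trimethylcyclohex-2-en-1-yl]methyl}sulfonyl)-1H-tetrazole | CC1=CCCC(C)(C)[C@@H]1CS(=O)(=O)c1nnnn1-c1ccccc1 | intermediate
9 | (4S)-3,5,5-trimethyl-4-{[(1-phenyl-1H-tetrazol-5-yl)sulfonyl]methyl}cyclohex-2-en-1-one | CC1=CC(=O)CC(C)(C)[C@@H]1CS(=O)(=O)c1nnnn1-c1ccccc1 | intermediate
10 | (1S,4S)-3,5,5-trimethyl-4-{[(1-phenyl-1H-tetrazol-5-yl)sulfonyl]methyl}cyclohex-2-en-1-ol | O=S(=O)(c1nnnn1-c1ccccc1)C[C@@H]1C(C)=C[C@@H](O)CC1(C)C | intermediate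
11 | 5-({[(1S,4S)-4-{[tert-butyl(dimethyl)silyl]oxy}-2,6,6-trimethylcyclohex-2-en-1-yl]methyl}sulfonyl)-1-phenyl-1H-tetrazole | O=S(=O)(c1nnnn1-c1ccccc1)C[C@@H]1C(C)=C[C@@H](O[Si](C)(C)C(C)(C)C)CC1(C)C | intermediate
12 | (2E,4E,6E,8E,10E,12E,14E)-2,6,11,15-tetramethylhexadeca-2,4,6,8,10,12,14-heptaenedial (crocetindial) | O=C/C(C)=C/C=C/C(C)=C/C=C/C=C(C)/C=C/C=C(C)/C=O | starting material
13 | potassium [(1-phenyl-1H-tetrazol-5-yl)sulfonyl][(1S)-2,6,6-trimethylcyclohex-2-en-1-yl]methanide | [K+].CC1=CCCC(C)(C)[C@@H]1[CH-]S(=O)(=O)c1nnnn1-c1ccccc1 | intermediate (not isolated)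
14 | potassium (3E,5E,7E,9E,11E,13E,15E)-3,7,12,16-tetramethyl-17-oxo-1-[(1-phenyl-1H-tetrazol-5-yl)sulfonyl]-1-[(1S)-2,6,6-trimethylcyclohex-2-en-1-yl]heptadeca-3,5,7,9,11,13,15-heptaen-2-olate (epimers at chain C1 and C2) | CC1=CCCC(C)(C)[C@@H]1C(S(=O)(=O)c1nnnn1-c1ccccc1)C([O-])/C(C)=C/C=C/C(C)=C/C=C/C=C(C)/C=C/C=C(C)/C=O.[K+] | intermediate (not isolated)
15 | (2E,4E,6E,8E,10E,12E,14E,16E)-2,6,11,15-tetramethyl-17-[(1S)-2,6,6-trimethylcyclohex-2-en-1-yl]heptadeca-2,4,6,8,10,12,14,16-octaenal | CC1=CCCC(C)(C)[C@@H]1/C=C/C(C)=C/C=C/C(C)=C/C=C/C=C(C)/C=C/C=C(C)/C=O | intermediate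
16 | potassium [(1S,4S)-4-{[tert-butyl(dimethyl)silyl]oxy}-2,6,6-trimethylcyclohex-2-en-1-yl][(1-phenyl-1H-tetrazol-5-yl)sulfonyl]methanide | [K+].O=S(=O)(c1nnnn1-c1ccccc1)[CH-][C@@H]1C(C)=C[C@@H](O[Si](C)(C)C(C)(C)C)CC1(C)C | intermediate (not isolated)
17 | potassium β-alkoxy sulfone from 16 and 15: compound 18 with C7′H(SO2-tetrazolyl)–C8′H(OK) in place of C7′=C8′ (epimers at C7′ and C8′) | CC1=CCCC(C)(C)[C@@H]1/C=C/C(C)=C/C=C/C(C)=C/C=C/C=C(C)/C=C/C=C(C)/C([O-])C(S(=O)(=O)c1nnnn1-c1ccccc1)[C@@H]1C(C)=C[C@@H](O[Si](C)(C)C(C)(C)C)CC1(C)C.[K+] | intermediate (not isolated)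
18 | tert-butyl(dimethyl)({(1S,4S)-3,5,5-trimethyl-4-[(1E,3E,5E,7E,9E,11E,13E,15E,17E)-3,7,12,16-tetramethyl-18-[(1S)-2,6,6-trimethylcyclohex-2-en-1-yl]octadeca-1,3,5,7,9,11,13,15,17-nonaen-1-yl]cyclohex-2-en-1-yl}oxy)silane | CC1=CCCC(C)(C)[C@@H]1/C=C/C(C)=C/C=C/C(C)=C/C=C/C=C(C)/C=C/C=C(C)/C=C/[C@@H]1C(C)=C[C@@H](O[Si](C)(C)C(C)(C)C)CC1(C)C | intermediate
19 | (1S,4S)-3,5,5-trimethyl-4-[(1E,3E,5E,7E,9E,11E,13E,15E,17E)-3,7,12,16-tetramethyl-18-[(1S)-2,6,6-trimethylcyclohex-2-en-1-yl]octadeca-1,3,5,7,9,11,13,15,17-nonaen-1-yl]cyclohex-2-en-1-ol | CC1=CCCC(C)(C)[C@@H]1/C=C/C(C)=C/C=C/C(C)=C/C=C/C=C(C)/C=C/C=C(C)/C=C/[C@@H]1C(C)=C[C@@H](O)CC1(C)C | target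

## Step count and risks

Total step count: 11. Longest linear sequence: 10 steps (steps 1–8, 10, 11); the ring A branch (steps 1–5, 9, 10, 11) has 8.

Steps least certain to work:

Step 3 (key step). The [1,2] shift through a radical pair, or simple protonation of 5, may overtake the [2,3] shift, because the receiving carbon C6 is flanked by the quaternary C1 and the departing allyl fragment would be a stabilised radical. The fallback sets out from 2 and returns at 6, and replaces the unstabilised organolithium by a stabilised enediolate that can be warmed. Alkylation of 2 with bromoacetic acid (NaH, THF, reflux) would give {[(1R)-2,4,4-trimethylcyclohex-2-en-1-yl]oxy}acetic acid F1. Its dianion (LiN(i-Pr)2, 2.5 equiv, THF, −78 → 0 °C) should undergo the enolate variant of the [2,3]-Wittig rearrangement to hydroxy[(1S)-2,6,6-trimethylcyclohex-2-en-1-yl]acetic acid F2, with the same suprafacial transfer. Oxidative decarboxylation (Pb(OAc)4, CH2Cl2, 0 °C) would give (1S)-2,6,6-trimethylcyclohex-2-ene-1-carbaldehyde F3, which is reduced at once (NaBH4, MeOH, 0 °C) to 6 before the aldehyde can epimerise.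

Step 6. Hydrogen abstraction at the tertiary C6′–H or at the C5′ methyl group, and over-oxidation, may erode the site selectivity, and any base would trigger loss of sulfinate from the enone. The fallback sets out from 8 and returns at 9, and replaces C–H abstraction by oxygen transfer to the alkene. Epoxidation of 8 (mCPBA, NaHCO3, CH2Cl2, 0 °C) would give 1-phenyl-5-({[(2S)-1,3,3-trimethyl-7-oxabicyclo[4.1.0]heptan-2-yl]methyl}sulfonyl)-1H-tetrazole F4. Opening at the secondary carbon C4′ with sodium phenylselenide (PhSeSePh, NaBH4, EtOH) would give (6S)-1,5,5-trimethyl-2-(phenylselanyl)-6-{[(1-phenyl-1H-tetrazol-5-yl)sulfonyl]methyl}cyclohexan-1-ol F5. Its selenoxide (H2O2, THF) can eliminate only towards C3′ and so should give (6S)-1,5,5-trimethyl-6-{[(1-phenyl-1H-tetrazol-5-yl)sulfonyl]methyl}cyclohex-2-en-1-ol F6. Oxidative 1,3-transposition of this tertiary allylic alcohol (pyridinium chlorochromate, [C5H5NH][CrO3Cl], CH2Cl2) returns 9.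

Step 7. Facial selectivity may be poor: hydride delivery along the axial path past the C1′ methyl group, or reaction through the minor sofa conformer, leads to the cis alcohol. The fallback sets out from 9 and returns at 10, and makes the cis alcohol on purpose and inverts it. Luche reduction (NaBH4, CeCl3·7H2O, MeOH, −78 °C), in which the small hydride should take the axial path, would give (1R,4S)-3,5,5-trimethyl-4-{[(1-phenyl-1H-tetrazol-5-yl)sulfonyl]methyl}cyclohex-2-en-1-ol F7. Mitsunobu inversion with 4-nitrobenzoic acid (PPh3, DIAD, THF) would give (1S,4S)-3,5,5-trimethyl-4-{[(1-phenyl-1H-tetrazol-5-yl)sulfonyl]methyl}cyclohex-2-en-1-yl 4-nitrobenzoate F8, and methanolysis (K2CO3, MeOH, 0 °C) returns 10. Any cis alcohol formed in step 7 itself can enter the same sequence.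

Step 9. The second aldehyde group of the first-formed product may react as well, and E selectivity at C7=C8 may be incomplete (minor Z isomers would have to be removed or equilibrated with a trace of iodine). The fallback sets out from 12 and returns at 15, and moves the statistical operation to the cheapest compound so that the olefination runs on a mono-aldehyde with the sulfone in excess. Partial reduction of 12 (NaBH4, 0.3 equiv, THF/EtOH, −20 °C, unreacted 12 recycled) would give (2E,4E,6E,8E,10E,12E,14E)-16-hydroxy-2,6,11,15-tetramethylhexadeca-2,4,6,8,10,12,14-heptaenal F9. Silylation (TBSCl, imidazole, DMF) would give (2E,4E,6E,8E,10E,12E,14E)-16-{[tert-butyl(dimethyl)silyl]oxy}-2,6,11,15-tetramethylhexadeca-2,4,6,8,10,12,14-heptaenal F10. Julia–Kocienski olefination with 13 (from 8, 1.5 equiv) would give tert-butyl(dimethyl){[(2E,4E,6E,8E,10E,12E,14E,16E)-2,6,11,15-tetramethyl-17-[(1S)-2,6,6-trimethylcyclohex-2-en-1-yl]heptadeca-2,4,6,8,10,12,14,16-octaen-1-yl]oxy}silane F11. Desilylation (Bu4NF, THF) would give (2E,4E,6E,8E,10E,12E,14E,16E)-2,6,11,15-tetramethyl-17-[(1S)-2,6,6-trimethylcyclohex-2-en-1-yl]heptadeca-2,4,6,8,10,12,14,16-octaen-1-ol F12, and allylic oxidation (MnO2, CH2Cl2) returns 15.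

## Further compounds

F1 | step 3 | {[(1R)-2,4,4-trimethylcyclohex-2-en-1-yl]oxy}acetic acid | OC(=O)CO[C@@H]1CCC(C)(C)C=C1C
F2 | step 3 | hydroxy[(1S)-2,6,6-trimethylcyclohex-2-en-1-yl]acetic acid (both carbinol epimers) | CC1=CCCC(C)(C)[C@@H]1C(O)C(=O)O
F3 | step 3 | (1S)-2,6,6-trimethylcyclohex-2-ene-1-carbaldehyde | CC1=CCCC(C)(C)[C@@H]1C=O
F4 | step 6 | 1-phenyl-5-({[(2S)-1,3,3-trimethyl-7-oxabicyclo[4.1.0]heptan-2-yl]methyl}sulfonyl)-1H-tetrazole (both epoxide faces) | CC12OC1CCC(C)(C)[C@@H]2CS(=O)(=O)c1nnnn1-c1ccccc1
F5 | step 6 | (6S)-1,5,5-trimethyl-2-(phenylselanyl)-6-{[(1-phenyl-1H-tetrazol-5-yl)sulfonyl]methyl}cyclohexan-1-ol (C1 and C2 as set by trans opening) | CC1(O)C([Se]c2ccccc2)CCC(C)(C)[C@@H]1CS(=O)(=O)c1nnnn1-c1ccccc1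
F6 | step 6 | (6S)-1,5,5-trimethyl-6-{[(1-phenyl-1H-tetrazol-5-yl)sulfonyl]methyl}cyclohex-2-en-1-ol (C1 as set by the epoxide face) | CC1(O)C=CCC(C)(C)[C@@H]1CS(=O)(=O)c1nnnn1-c1ccccc1
F7 | step 7 | (1R,4S)-3,5,5-trimethyl-4-{[(1-phenyl-1H-tetrazol-5-yl)sulfonyl]methyl}cyclohex-2-en-1-ol | O=S(=O)(c1nnnn1-c1ccccc1)C[C@@H]1C(C)=C[C@H](O)CC1(C)C
F8 | step 7 | (1S,4S)-3,5,5-trimethyl-4-{[(1-phenyl-1H-tetrazol-5-yl)sulfonyl]methyl}cyclohex-2-en-1-yl 4-nitrobenzoate | O=S(=O)(c1nnnn1-c1ccccc1)C[C@@H]1C(C)=C[C@@H](OC(=O)c2ccc(cc2)[N+](=O)[O-])CC1(C)C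
F9 | step 9 | (2E,4E,6E,8E,10E,12E,14E)-16-hydroxy-2,6,11,15-tetramethylhexadeca-2,4,6,8,10,12,14-heptaenal | O=C/C(C)=C/C=C/C(C)=C/C=C/C=C(C)/C=C/C=C(C)/CO
F10 | step 9 | (2E,4E,6E,8E,10E,12E,14E)-16-{[tert-butyl(dimethyl)silyl]oxy}-2,6,11,15-tetramethylhexadeca-2,4,6,8,10,12,14-heptaenal | O=C/C(C)=C/C=C/C(C)=C/C=C/C=C(C)/C=C/C=C(C)/CO[Si](C)(C)C(C)(C)C
F11 | step 9 | tert-butyl(dimethyl){[(2E,4E,6E,8E,10E,12E,14E,16E)-2,6,11,15-tetramethyl-17-[(1S)-2,6,6-trimethylcyclohex-2-en-1-yl]heptadeca-2,4,6,8,10,12,14,16-octaen-1-yl]oxy}silane | CC1=CCCC(C)(C)[C@@H]1/C=C/C(C)=C/C=C/C(C)=C/C=C/C=C(C)/C=C/C=C(C)/CO[Si](C)(C)C(C)(C)C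
F12 | step 9 | (2E,4E,6E,8E,10E,12E,14E,16E)-2,6,11,15-tetramethyl-17-[(1S)-2,6,6-trimethylcyclohex-2-en-1-yl]heptadeca-2,4,6,8,10,12,14,16-octaen-1-ol | CC1=CCCC(C)(C)[C@@H]1/C=C/C(C)=C/C=C/C(C)=C/C=C/C=C(C)/C=C/C=C(C)/CO
A1 | alternative 1 | (3E)-4-[(1S)-2,6,6-trimethylcyclohex-2-en-1-yl]but-3-en-2-one ((S)-α-ionone) | CC1=CCCC(C)(C)[C@@H]1/C=C/C(C)=O
A2 | alternative 1 | {(2E,4E)-3-methyl-5-[(1S)-2,6,6-trimethylcyclohex-2-en-1-yl]penta-2,4-dien-1-yl}(triphenyl)phosphonium bromide | CC1=CCCC(C)(C)[C@@H]1/C=C/C(C)=C/C[P+](c1ccccc1)(c1ccccc1)c1ccccc1.[Br-]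
A3 | alternative 1 | {(2E,4E)-5-[(1S,4S)-4-hydroxy-2,6,6-trimethylcyclohex-2-en-1-yl]-3-methylpenta-2,4-dien-1-yl}(triphenyl)phosphonium bromide | c1ccccc1[P+](c1ccccc1)(c1ccccc1)C/C=C(C)/C=C/[C@@H]1C(C)=C[C@@H](O)CC1(C)C.[Br-]
A4 | alternative 1 | (2E,4E,6E)-2,7-dimethylocta-2,4,6-trienedial | O=C/C(C)=C/C=C/C=C(C)/C=O
A5 | alternative 2 | 5-{[(2E)-3,7-dimethylocta-2,6-dien-1-yl]sulfonyl}-1-phenyl-1H-tetrazole | CC(C)=CCC/C(C)=C/CS(=O)(=O)c1nnnn1-c1ccccc1
A6 | alternative 3 | ethyl [(1S)-2,6,6-trimethylcyclohex-2-en-1-yl]acetate | CCOC(=O)C[C@@H]1C(C)=CCCC1(C)C
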